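## Retrosynthetic overview

- Target as encoded by the SMILES: a cis-fused decalin (H-4a and 8a-CH3 on the same face), (3S)-5-[(1R,2R,4aR,8aS)-2-acetoxy-2,5,5,8a-tetramethyldecahydronaphthalen-1-yl]-3-methylpentanoic acid, i.e. the ring-fusion epimer of labdanolic acid acetate.
- Late stage: acid ⇐ methyl ester; acetate ⇐ tertiary alcohol; H-1 ⇐ hydroxyl-directed hydrogenation of an exocyclic C-1 alkylidene; C-2 carbinol ⇐ CH3 addition to the enone.
- Enone ⇐ Horner–Wadsworth–Emmons union of a bicyclic β-keto phosphonate with methyl (3S)-3-methyl-5-oxopentanoate (from 3-methylglutaric anhydride).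
- Both rings ⇐ one proton-initiated, enantioselective cation–olefin bicyclization of an acyclic (Z)-polyene keto phosphonate (ring A closes first, ring B second, as in the labdane cyclase cascade); the Z olefin gives the cis fusion. Polyene ⇐ nerol + dimethyl (2-oxopropyl)phosphonate.
- The ring-B cation is not trapped by oxygen directly: in the cis series, anti addition through chair transition states would give the C-1/C-2 diepimeric pattern, so both centres are set afterwards under reagent control.

Assumption: the SMILES is taken literally (cis ring fusion); anions made by deprotonation in the flask and borate or cerium alkoxides cleaved on work-up are treated as activated forms of the numbered compounds and are not numbered separately.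

## Route

Step 1
Reactants: 1 nerol, (2Z)-3,7-dimethylocta-2,6-dien-1-ol
Product: 2 neryl bromide, (2Z)-1-bromo-3,7-dimethylocta-2,6-diene
Conditions: PBr3 (0.4 equiv), Et2O, −10 °C
Reagents that add atoms: phosphorus tribromide, BrP(Br)Br
Why: Low-temperature SN2 bromination of the primary allylic alcohol through its phosphite ester keeps the 2Z geometry that later dictates the cis ring fusion; no stereocenter is formed.

Step 2
Reactants: 2 neryl bromide; 3 dimethyl (2-oxopropyl)phosphonate
Product: 4 dimethyl [(5Z)-6,10-dimethyl-2-oxoundeca-5,9-dien-1-yl]phosphonate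
Conditions: 3, NaH, THF, 0 °C; n-BuLi, 0 °C; then 2, 0 °C to rt; aq. NH4Cl
Reagents that add atoms: none
Why: Dianion alkylation of a β-keto phosphonate (Weiler/Grieco type): the more basic terminal carbanion attacks the allylic bromide by SN2, leaving the Z olefin and the phosphonate-activated CH2 intact.

Step 3
Reactants: 4 dimethyl [(5Z)-6,10-dimethyl-2-oxoundeca-5,9-dien-1-yl]phosphonate
Product: 5 dimethyl [(4aR,8aS)-5,5,8a-trimethyl-2-oxodecahydronaphthalen-1-yl]phosphonate (cis-fused; mixture of C-1 epimers)
Conditions: (R)-2-(2-fluorobenzyloxy)-2′-hydroxy-1,1′-binaphthyl (1.2 equiv), SnCl4 (2.3 equiv), toluene, −78 °C, 48 h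
Reagents that add atoms: none
Why: Proposed new method: the SnCl4-bound binaphthol (a Lewis-acid-assisted chiral Brønsted acid) protonates the terminal isopropylidene while a second SnCl4 chelates the keto phosphonate as its enol, so rings A and B close in one anti-addition cascade (Stork–Eschenmoser) in which the Z olefin fixes H-4a and 8a-CH3 cis and the chiral proton donor fixes the absolute sense (4aR,8aS; the mirror-image binaphthol is used if the sense proves opposite); the closest known reactions are the SnCl4-mediated cyclization of polyene β-keto esters and the enantioselective cyclization of polyprenoids with this same chiral acid; C-1 is left as an epimer mixture because it becomes sp2 in step 7.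

Step 4
Reactants: 6 3-methylglutaric anhydride (4-methyloxane-2,6-dione)
Product: 7 (3S)-5-methoxy-3-methyl-5-oxopentanoic acid
Conditions: MeOH (10 equiv), (DHQD)2AQN (10 mol %), Et2O, −40 °C
Reagents that add atoms: methanol, CO
Why: Cinchona-alkaloid-catalysed desymmetrising methanolysis of the prochiral anhydride (general-base catalysis) creates the S centre that becomes C-3 of the side chain; the pseudo-enantiomeric (DHQ)2AQN gives the antipode and is used instead should the sense prove opposite.

Step 5
Reactants: 7 (3S)-5-methoxy-3-methyl-5-oxopentanoic acid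
Product: 8 methyl (3S)-5-hydroxy-3-methylpentanoate
Conditions: BH3·SMe2, THF, −10 to 0 °C; MeOH quench
Reagents that add atoms: none
Why: Chemoselective borane reduction of the free carboxylic acid (via the acyloxyborane) in the presence of the methyl ester; the stereocenter is untouched and stays S because the ester arm still ranks higher.

Step 6
Reactants: 8 methyl (3S)-5-hydroxy-3-methylpentanoate
Product: 9 methyl (3S)-3-methyl-5-oxopentanoate
Conditions: PhI(OAc)2, TEMPO (10 mol %), CH2Cl2, rt
Reagents that add atoms: none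
Why: TEMPO-catalysed oxidation with PhI(OAc)2 stops cleanly at the aldehyde and cannot epimerise the β-stereocenter.

Step 7
Reactants: 5 dimethyl [(4aR,8aS)-5,5,8a-trimethyl-2-oxodecahydronaphthalen-1-yl]phosphonate; 9 methyl (3S)-3-methyl-5-oxopentanoate
Product: 10 methyl (3S)-3-methyl-5-[(4aR,8aS)-5,5,8a-trimethyl-2-oxooctahydronaphthalen-1(2H)-ylidene]pentanoate (alkene geometry immaterial)
Conditions: NaH, THF, 0 °C; then 9, rt to 50 °C
Reagents that add atoms: none
Why: Horner–Wadsworth–Emmons olefination of the cyclic β-keto phosphonate anion with an unhindered aliphatic aldehyde gives the exocyclic enone; the phosphorus-bearing stereocenter disappears and the E/Z geometry does not matter because step 9 saturates this alkene.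

Step 8
Reactants: 10 methyl (3S)-3-methyl-5-[(4aR,8aS)-5,5,8a-trimethyl-2-oxooctahydronaphthalen-1(2H)-ylidene]pentanoate
Product: 11 methyl (3S)-5-[(2R,4aR,8aS)-2-hydroxy-2,5,5,8a-tetramethyloctahydronaphthalen-1(2H)-ylidene]-3-methylpentanoate
Conditions: MeLi, CeCl3, THF, −78 °C; aq. NH4Cl
Reagents that add atoms: methyllithium, [Li]C
Why: Organocerium 1,2-addition (Imamoto) to the enone, non-basic and inert to the ester at −78 °C; in the favoured cis-decalin conformer the ring-A methylene C-8 is axial on the ketone ring and 1,3 to the carbonyl, so CH3 enters from the opposite face (the face of the angular methyl) and the new OH is axial and α (2R), with no axial group at the sp2 C-1 to oppose this.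

Step 9
Reactants: 11 methyl (3S)-5-[(2R,4aR,8aS)-2-hydroxy-2,5,5,8a-tetramethyloctahydronaphthalen-1(2H)-ylidene]-3-methylpentanoate
Product: 12 methyl (3S)-5-[(1R,2R,4aR,8aS)-2-hydroxy-2,5,5,8a-tetramethyldecahydronaphthalen-1-yl]-3-methylpentanoate
Conditions: [Ir(cod)(PCy3)(py)]PF6 (5 mol %), H2 (1 atm), CH2Cl2, rt
Reagents that add atoms: none
Why: Hydroxyl-directed homogeneous hydrogenation (Crabtree): iridium bound to the tertiary allylic OH adds H2 to the exocyclic alkene on the OH face, so H-1 is cis to OH (1R) and the side chain lies on the face of the angular methyl, whatever the alkene geometry.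

Step 10
Reactants: 12 methyl (3S)-5-[(1R,2R,4aR,8aS)-2-hydroxy-2,5,5,8a-tetramethyldecahydronaphthalen-1-yl]-3-methylpentanoate
Product: 13 methyl (3S)-5-[(1R,2R,4aR,8aS)-2-acetoxy-2,5,5,8a-tetramethyldecahydronaphthalen-1-yl]-3-methylpentanoate
Conditions: AcCl, N,N-dimethylaniline, CH2Cl2, 40 °C
Reagents that add atoms: acetyl chloride, CC(=O)Cl
Why: Acylation of the hindered tertiary alcohol with acetyl chloride and an aniline base; the C–O bond at C-2 is not broken, so the configuration is retained.

Step 11
Reactants: 13 methyl (3S)-5-[(1R,2R,4aR,8aS)-2-acetoxy-2,5,5,8a-tetramethyldecahydronaphthalen-1-yl]-3-methylpentanoate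
Product: 14 (3S)-5-[(1R,2R,4aR,8aS)-2-acetoxy-2,5,5,8a-tetramethyldecahydronaphthalen-1-yl]-3-methylpentanoic acid (target)
Conditions: LiOH (1.5 equiv), THF/H2O, 0 °C to rt; aq. HCl to pH 3
Reagents that add atoms: lithium hydroxide, [Li+].[OH-]
Why: Saponification of the unhindered chain methyl ester is far faster than that of the crowded tertiary acetate, so controlled LiOH hydrolysis frees the acid without touching the acetate or any stereocenter.

## Compound list

1 | nerol, (2Z)-3,7-dimethylocta-2,6-dien-1-ol | CC(C)=CCC/C(C)=C\CO | starting material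
2 | neryl bromide, (2Z)-1-bromo-3,7-dimethylocta-2,6-diene | CC(C)=CCC/C(C)=C\CBr | intermediate
3 | dimethyl (2-oxopropyl)phosphonate | COP(=O)(OC)CC(C)=O | starting material
4 | dimethyl [(5Z)-6,10-dimethyl-2-oxoundeca-5,9-dien-1-yl]phosphonate | COP(=O)(OC)CC(=O)CC/C=C(C)\CCC=C(C)C | intermediate
5 | dimethyl [(4aR,8aS)-5,5,8a-trimethyl-2-oxodecahydronaphthalen-1-yl]phosphonate (cis-fused, C-1 epimers) | O=C1CC[C@@H]2C(C)(C)CCC[C@]2(C)C1P(=O)(OC)OC | intermediate
6 | 3-methylglutaric anhydride | CC1CC(=O)OC(=O)C1 | starting material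
7 | (3S)-5-methoxy-3-methyl-5-oxopentanoic acid | COC(=O)C[C@@H](C)CC(=O)O | intermediate
8 | methyl (3S)-5-hydroxy-3-methylpentanoate | COC(=O)C[C@@H](C)CCO | intermediate
9 | methyl (3S)-3-methyl-5-oxopentanoate | COC(=O)C[C@@H](C)CC=O | intermediate
10 | methyl (3S)-3-methyl-5-[(4aR,8aS)-5,5,8a-trimethyl-2-oxooctahydronaphthalen-1(2H)-ylidene]pentanoate | COC(=O)C[C@@H](C)CC=C1C(=O)CC[C@@H]2C(C)(C)CCC[C@]12C | intermediate
11 | methyl (3S)-5-[(2R,4aR,8aS)-2-hydroxy-2,5,5,8a-tetramethyloctahydronaphthalen-1(2H)-ylidene]-3-methylpentanoate | COC(=O)C[C@@H](C)CC=C1[C@](C)(O)CC[C@@H]2C(C)(C)CCC[C@]12C | intermediate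
12 | methyl (3S)-5-[(1R,2R,4aR,8aS)-2-hydroxy-2,5,5,8a-tetramethyldecahydronaphthalen-1-yl]-3-methylpentanoate | COC(=O)C[C@@H](C)CC[C@H]1[C@](C)(O)CC[C@@H]2C(C)(C)CCC[C@]12C | intermediate
13 | methyl (3S)-5-[(1R,2R,4aR,8aS)-2-acetoxy-2,5,5,8a-tetramethyldecahydronaphthalen-1-yl]-3-methylpentanoate | COC(=O)C[C@@H](C)CC[C@H]1[C@](C)(OC(C)=O)CC[C@@H]2C(C)(C)CCC[C@]12C | intermediate
14 | (3S)-5-[(1R,2R,4aR,8aS)-2-acetoxy-2,5,5,8a-tetramethyldecahydronaphthalen-1-yl]-3-methylpentanoic acid | CC(=O)O[C@]1(C)CC[C@@H]2C(C)(C)CCC[C@]2(C)[C@H]1CC[C@H](C)CC(=O)O | target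

## Step count and risks

Total steps: 11. Longest linear sequence: 8 (steps 1, 2, 3, 7, 8, 9, 10, 11); steps 4 to 6 make the side-chain aldehyde.

**Step 3 (the bicyclization).** It can fail in enantioselectivity (achiral proton sources compete), in stereospecificity (stepwise closure gives trans-fused material) or by O- instead of C-termination. The fallback sets out from 4 and comes back at 5, and makes the absolute sense predictable. Asymmetric epoxidation of the terminal olefin of 4 (fructose-derived Shi ketone of the hand that gives the S oxirane, KHSO5, K2CO3, MeCN/dimethoxymethane, 0 °C) gives dimethyl [(5Z)-8-[(2S)-3,3-dimethyloxiran-2-yl]-6-methyl-2-oxooct-5-en-1-yl]phosphonate F1. Epoxide-initiated cyclization (SnCl4, CH2Cl2, −78 °C) runs through a chair ring A with the C–O bond equatorial and gives dimethyl [(4aR,6S,8aS)-6-hydroxy-5,5,8a-trimethyl-2-oxodecahydronaphthalen-1-yl]phosphonate F2. The extra hydroxyl is then removed by Barton–McCombie deoxygenation: 1,1′-thiocarbonyldiimidazole gives the 6-O-(imidazol-1-ylthiocarbonyl) derivative of the hydroxy phosphonate F3, and Bu3SnH/AIBN in toluene at 100 °C gives 5.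

**Step 7 (olefination at a carbon flanked by a quaternary centre).** The phosphonate anion may be too hindered to add. The fallback sets out from 2 and comes back at 10, replacing the phosphonate by a carboxyl group that is lost in the condensation. The dianion of benzyl acetoacetate is alkylated with 2 to give benzyl (6Z)-7,11-dimethyl-3-oxododeca-6,10-dienoate F4. The acid system of step 3 closes both rings to benzyl (4aR,8aS)-5,5,8a-trimethyl-2-oxodecahydronaphthalene-1-carboxylate F5 (β-keto ester termination is the best-precedented case). Hydrogenolysis (H2, Pd/C, EtOAc, 0 °C) gives (4aR,8aS)-5,5,8a-trimethyl-2-oxodecahydronaphthalene-1-carboxylic acid F6. This is condensed at once with 9 (pyrrolidine, AcOH, toluene, 40 °C) in a decarboxylative Knoevenagel-type reaction to give 10.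

**Step 8 (facial selectivity of the methyl addition).** The two cis-decalin conformers of 10 are not far apart in energy, and the minor one would expose the α face. If the 2-epimer of 11 predominates, the roles of carbon and oxygen at C-2 are exchanged; this fallback sets out from 10 and comes back at 11. Wittig methylenation (Ph3P=CH2, THF) gives methyl (3S)-3-methyl-5-[(4aR,8aS)-5,5,8a-trimethyl-2-methylideneoctahydronaphthalen-1(2H)-ylidene]pentanoate F7. OsO4 (cat.)/N-methylmorpholine N-oxide dihydroxylates the unhindered 1,1-disubstituted terminus from the same open face, now placing oxygen there, to give methyl (3S)-5-[(2R,4aR,8aS)-2-hydroxy-2-(hydroxymethyl)-5,5,8a-trimethyloctahydronaphthalen-1(2H)-ylidene]-3-methylpentanoate F8. I2/PPh3/imidazole converts the primary hydroxyl into methyl (3S)-5-[(2R,4aR,8aS)-2-hydroxy-2-(iodomethyl)-5,5,8a-trimethyloctahydronaphthalen-1(2H)-ylidene]-3-methylpentanoate F9. Bu3SnH/AIBN reduces CH2I to CH3 and gives 11.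

## Further compounds

F1 | step 3 | dimethyl [(5Z)-8-[(2S)-3,3-dimethyloxiran-2-yl]-6-methyl-2-oxooct-5-en-1-yl]phosphonate | COP(=O)(OC)CC(=O)CC/C=C(C)\CC[C@@H]1OC1(C)C
F2 | step 3 | dimethyl [(4aR,6S,8aS)-6-hydroxy-5,5,8a-trimethyl-2-oxodecahydronaphthalen-1-yl]phosphonate | O=C1CC[C@@H]2C(C)(C)[C@@H](O)CC[C@]2(C)C1P(=O)(OC)OC
F3 | step 3 | 6-O-(imidazol-1-ylthiocarbonyl) derivative of the hydroxy phosphonate | O=C1CC[C@@H]2C(C)(C)[C@@H](OC(=S)n3ccnc3)CC[C@]2(C)C1P(=O)(OC)OC
F4 | step 7 | benzyl (6Z)-7,11-dimethyl-3-oxododeca-6,10-dienoate | O=C(CC(=O)CC/C=C(C)\CCC=C(C)C)OCc1ccccc1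
F5 | step 7 | benzyl (4aR,8aS)-5,5,8a-trimethyl-2-oxodecahydronaphthalene-1-carboxylate | O=C1CC[C@@H]2C(C)(C)CCC[C@]2(C)C1C(=O)OCc1ccccc1
F6 | step 7 | (4aR,8aS)-5,5,8a-trimethyl-2-oxodecahydronaphthalene-1-carboxylic acid | O=C1CC[C@@H]2C(C)(C)CCC[C@]2(C)C1C(=O)O
F7 | step 8 | methyl (3S)-3-methyl-5-[(4aR,8aS)-5,5,8a-trimethyl-2-methylideneoctahydronaphthalen-1(2H)-ylidene]pentanoate | COC(=O)C[C@@H](C)CC=C1C(=C)CC[C@@H]2C(C)(C)CCC[C@]12C
F8 | step 8 | methyl (3S)-5-[(2R,4aR,8aS)-2-hydroxy-2-(hydroxymethyl)-5,5,8a-trimethyloctahydronaphthalen-1(2H)-ylidene]-3-methylpentanoate | COC(=O)C[C@@H](C)CC=C1[C@](CO)(O)CC[C@@H]2C(C)(C)CCC[C@]12C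
F9 | step 8 | methyl (3S)-5-[(2R,4aR,8aS)-2-hydroxy-2-(iodomethyl)-5,5,8a-trimethyloctahydronaphthalen-1(2H)-ylidene]-3-methylpentanoate | COC(=O)C[C@@H](C)CC=C1[C@](CI)(O)CC[C@@H]2C(C)(C)CCC[C@]12C
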